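A flask cannot turn over more substrate than its partner can pay for, and the readings give left-handed substrate and the products but not partner, so I have to assume the price.

| setting | maple | alder | larch | flask |
|---|---|---|---|---|
| left-handed substrate | 0.20 M | 0.20 M | 0.10 M | 0.20 M |
| right-handed substrate | 0.20 M | 0.20 M | 0.10 M | 0.20 M |
| partner | 0.30 M | 1.2 M | 0.60 M | 0.600 M |
| precatalyst | 20 mM | 20 mM | 20 mM | 20 mM |
| remark | run made earlier | run made earlier | run made earlier |  |
| time |  |  |  | 8.0 min |

| run | time / min | left-handed product / % | right-handed product / % | left-handed substrate / % |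
|---|---|---|---|---|
| maple | 0.667 | 2 | 2 | 44 |
| maple | 1.33 | 6 | 7 | 44 |
| maple | 2.00 | 11 | 6 | 39 |
| maple | 3.00 | 14 | 4 | 35 |
| maple | 4.00 | 17 | 8 | 36 |
| maple | 5.00 | 17 | 10 | 35 |
| alder | 0.250 | 4 | 6 | 40 |
| alder | 0.667 | 22 | 11 | 31 |
| alder | 1.33 | 23 | 17 | 25 |
| alder | 2.00 | 32 | 24 | 17 |
| alder | 3.00 | 36 | 29 | 9 |
| alder | 4.00 | 43 | 33 | 10 |
| alder | 5.00 | 45 | 37 | 2 |
| larch | 0.417 | 9 | 2 | 45 |
| larch | 1.33 | 13 | 10 | 38 |
| larch | 2.00 | 19 | 10 | 29 |
| larch | 3.00 | 29 | 16 | 21 |
| larch | 5.00 | 35 | 26 | 18 |

(scatter of a reading: 2 percentage points)

1. excess of left-handed product over right-handed product in the product at 25 s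
2. excess of left-handed product over right-handed product in the product at 8.0 min
3. part of the left-handed substrate and right-handed substrate charged together that has reacted at 8.0 min

- catalyst is single-handed; left-handed substrate and right-handed substrate are mirror images of each other, charged as a racemate, each of them at the stated concentration
- the analysis behind the earlier runs scatters by 2 percentage points, standard deviation
- an excess is below zero if the other one leads

I take one partner per turnover and one to wake each precatalyst. Turning the whole racemate in this flask then costs 0.420 M, the partner bill, which is less than the 0.600 M charged, so I expect no cap from partner here.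

Now the speed. The larch readings show 61.0 % as product at 5.00 min, and by the same price its c(partner) averages 0.529 M. Taking the rate as first-order in the substrates and in partner, I get 0.356 L mol⁻¹ min⁻¹. Maple, reckoned the same way, gives a lower 0.267 L mol⁻¹ min⁻¹, so what follows may lean high.

With c(partner) held at its charge, I reckon 81.9 % reacted for the flask. That is the weak link, since those turnovers cost partner. Charging them at the bill's price lowers the average c(partner) to 0.426 M and the conversion to 70.3 %. One more pass gives 72.2 %, and I commit to that.

The forecast, which differs from my figure, gives, in the order asked, 26 %, 19 % and 50 %, reading maple as “nearly 3 partner consumed per substrate”.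

The flask gives, in the same order, 28.4 %, 17.1 % and 64.7 % reacted, the last 7.5 percentage points below my figure.

    partner + precatalyst → catalyst + spent reagent (k = 0.0880 L mol⁻¹ s⁻¹)
    partner → decomposition product (k = 1.30 × 10⁻⁵ s⁻¹)
    catalyst ⇌ dormant form (K = 5.90, k = 0.150 s⁻¹)
    partner + catalyst + right-handed substrate → catalyst + right-handed product (k = 1.30 L² mol⁻² s⁻¹)
    partner + catalyst + left-handed substrate → catalyst + left-handed product (k = 2.40 L² mol⁻² s⁻¹)

At 8.0 min the left-handed substrate in the flask keeps 24 % of its charge, less than the partner's 53 %. The bill prices 64.7 % at 0.279 M, leaving 53.5 % of the partner.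

With 0.15 M of partner in the same flask, the bill exceeds the charge, so partner is the limiting reagent and the count allows at most 32.5 % reacted. The computed flask reaches 18.2 % at 8.0 min, with 38 % of its partner left.

The runs are calculated for substances that don't exist, and the scatter is random.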